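**Assumption:** germacrane numbering is used for positions (C1=C10, C2, C3‑OH, C4=C5, lactone O on C6, C7, C8‑OAng, C9‑OAc, C11=C13H2, C12=O); the target is read as 3S,6R,7S,8R,9S with 1(10)Z,4E and a Z (angelate) ester.

## Retrosynthetic overview

1. Target ⇐ O3 desilylation ⇐ ring‑closing metathesis at C1=C10 (Z) of an acyclic diene lactone; the ten‑membered carbocycle is the last ring formed.
2. Diene lactone ⇐ O9 acetate and O8 angelate ⇐ zinc Barbier union at C7–C8 of a west 3‑(bromomethyl)butenolide with an east α‑silyloxy aldehyde; this step turns the butenolide into the trans α‑methylene‑γ‑lactone and sets C7 and C8.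
3. West fragment (C1–C7, C11–C13): butenolide (first ring) by palladium carbonylation of a Z‑iodoallylic alcohol, made by directed hydroalumination/iodination of a propargylic alcohol from asymmetric alkynylation (C6) of an enal; C3 from Brown allylation of ethyl 3‑methyl‑4‑oxocrotonate.
4. East fragment (C8–C10): (S)‑3‑methyl‑2‑silyloxybut‑3‑enal from D‑mannitol diacetonide (C9 from the chiral pool).
5. Ring order: five‑membered lactone first (as butenolide), ten‑membered ring last.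

## Route

**West fragment**

Step 1
Reactants: 1 ethyl (2E)-3-methyl-4-oxobut-2-enoate
Product: 2 ethyl (2E,4S)-4-hydroxy-3-methylhepta-2,6-dienoate
Conditions: (−)-Ipc2B(allyl) (1 M in pentane, 1.3 equiv), Et2O, −78 °C; then HOCH2CH2NH2, rt
Reagents that add atoms: (−)-B-allyldiisopinocampheylborane, C=CCB([C@@H]1C[C@@H]2C[C@H]([C@H]1C)C2(C)C)[C@@H]1C[C@@H]2C[C@H]([C@H]1C)C2(C)C
Why: Brown asymmetric allylboration; the (+)-α-pinene-derived reagent delivers allyl through a chair transition state to the Si face of the aldehyde, setting C3 as S, and the enoate is inert at −78 °C.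

Step 2
Reactants: 2 ethyl (2E,4S)-4-hydroxy-3-methylhepta-2,6-dienoate
Product: 3 ethyl (2E,4S)-4-[(tert-butyldimethylsilyl)oxy]-3-methylhepta-2,6-dienoate
Conditions: TBSCl, imidazole, DMF, rt
Reagents that add atoms: tert-butyldimethylsilyl chloride, CC(C)(C)[Si](C)(C)Cl
Why: Standard silyl ether formation protects the C3 hydroxyl until the last step without touching the stereocentre.

Step 3
Reactants: 3 ethyl (2E,4S)-4-[(tert-butyldimethylsilyl)oxy]-3-methylhepta-2,6-dienoate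
Product: 4 (2E,4S)-4-[(tert-butyldimethylsilyl)oxy]-3-methylhepta-2,6-dien-1-ol
Conditions: i-Bu2AlH (2.5 equiv), CH2Cl2, −78 °C; aq. potassium sodium tartrate
Reagents that add atoms: none
Why: 1,2-Reduction of the enoate by the aluminium hydride gives the allylic alcohol with the E alkene intact.

Step 4
Reactants: 4 (2E,4S)-4-[(tert-butyldimethylsilyl)oxy]-3-methylhepta-2,6-dien-1-ol
Product: 5 (2E,4S)-4-[(tert-butyldimethylsilyl)oxy]-3-methylhepta-2,6-dienal
Conditions: MnO2 (20 equiv), CH2Cl2, rt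
Reagents that add atoms: none
Why: Chemoselective allylic oxidation gives the β,β-disubstituted enal (C6 aldehyde) without E/Z erosion.

Step 5
Reactants: 6 prop-2-yn-1-ol
Product: 7 triethyl(prop-2-yn-1-yloxy)silane
Conditions: Et3SiCl, imidazole, CH2Cl2, 0 °C to rt
Reagents that add atoms: triethylsilyl chloride, CC[Si](Cl)(CC)CC
Why: Silylation leaves only one free hydroxyl in the later propargylic diol derivative, which is needed to direct the hydroalumination in step 7.

Step 6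
Reactants: 5 (2E,4S)-4-[(tert-butyldimethylsilyl)oxy]-3-methylhepta-2,6-dienal; 7 triethyl(prop-2-yn-1-yloxy)silane
Product: 9 (4R,5E,7S)-7-[(tert-butyldimethylsilyl)oxy]-6-methyl-1-[(triethylsilyl)oxy]deca-5,9-dien-2-yn-4-ol, via alkynyl(methyl)zinc 8 (not isolated)
Conditions: 7 (3 equiv), Me2Zn (3 equiv), (S,S)-ProPhenol (20 mol%), Ph3P=O (40 mol%), toluene, 0–4 °C, 48 h; aq. NH4Cl
Reagents that add atoms: none
Why: Trost zinc–ProPhenol asymmetric alkynylation; the dinuclear zinc complex adds the alkynyl group 1,2 to the Si face of the enal, setting C6 as R (sense to be confirmed by Mosher analysis).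

Step 7
Reactants: 9 (4R,5E,7S)-7-[(tert-butyldimethylsilyl)oxy]-6-methyl-1-[(triethylsilyl)oxy]deca-5,9-dien-2-yn-4-ol
Product: 11 (2Z,4R,5E,7S)-7-[(tert-butyldimethylsilyl)oxy]-2-iodo-6-methyl-1-[(triethylsilyl)oxy]deca-2,5,9-trien-4-ol, via cyclic vinylalanate 10 (not isolated)
Conditions: NaAlH2(OCH2CH2OMe)2 (2.5 equiv), THF, 0 °C to rt; EtOAc, then I2, −78 to 0 °C; aq. Na2S2O3
Reagents that add atoms: iodine, II
Why: Hydroxyl-directed trans-hydroalumination puts hydride on C7 and aluminium on C11 in a five-membered alanate, and iodinolysis with retention gives the Z-iodoalkene with iodine cis to the C6 carbinol.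

Step 8
Reactants: 11 (2Z,4R,5E,7S)-7-[(tert-butyldimethylsilyl)oxy]-2-iodo-6-methyl-1-[(triethylsilyl)oxy]deca-2,5,9-trien-4-ol
Product: 12 (5R)-5-{(1E,3S)-3-[(tert-butyldimethylsilyl)oxy]-2-methylhexa-1,5-dien-1-yl}-3-{[(triethylsilyl)oxy]methyl}furan-2(5H)-one
Conditions: PdCl2(PPh3)2 (5 mol%), CO (1 atm), K2CO3, THF, 25 °C
Reagents that add atoms: carbon monoxide, [C-]#[O+]
Why: Carbonylative lactonization; oxidative addition of the vinyl iodide to zerovalent palladium, CO insertion and capture of the acyl-palladium by the cis C6 hydroxyl close the butenolide without touching C6.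

Step 9
Reactants: 12 (5R)-5-{(1E,3S)-3-[(tert-butyldimethylsilyl)oxy]-2-methylhexa-1,5-dien-1-yl}-3-{[(triethylsilyl)oxy]methyl}furan-2(5H)-one
Product: 13 (5R)-5-{(1E,3S)-3-[(tert-butyldimethylsilyl)oxy]-2-methylhexa-1,5-dien-1-yl}-3-(hydroxymethyl)furan-2(5H)-one
Conditions: PPTS (10 mol%), MeOH, 0 °C
Reagents that add atoms: none
Why: Acid-catalysed methanolysis removes the primary allylic triethylsilyl ether much faster than the secondary tert-butyldimethylsilyl ether.

Step 10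
Reactants: 13 (5R)-5-{(1E,3S)-3-[(tert-butyldimethylsilyl)oxy]-2-methylhexa-1,5-dien-1-yl}-3-(hydroxymethyl)furan-2(5H)-one
Product: 14 (5R)-3-(bromomethyl)-5-{(1E,3S)-3-[(tert-butyldimethylsilyl)oxy]-2-methylhexa-1,5-dien-1-yl}furan-2(5H)-one
Conditions: CBr4, PPh3, CH2Cl2, 0 °C
Reagents that add atoms: carbon tetrabromide, BrC(Br)(Br)Br
Why: Appel bromination converts the primary allylic alcohol to the bromide under neutral conditions that do not epimerise the γ-position of the butenolide.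

**East fragment**

Step 11
Reactants: 15 1,2:5,6-di-O-isopropylidene-D-mannitol
Product: 16 (4R)-2,2-dimethyl-1,3-dioxolane-4-carbaldehyde
Conditions: NaIO4, aq. NaHCO3, CH2Cl2, rt
Reagents that add atoms: none
Why: Periodate glycol cleavage of the central diol gives two molecules of (R)-glyceraldehyde acetonide, whose stereocentre becomes C9.

Step 12
Reactants: 16 (4R)-2,2-dimethyl-1,3-dioxolane-4-carbaldehyde
Product: 17 (1RS)-1-[(4R)-2,2-dimethyl-1,3-dioxolan-4-yl]ethan-1-ol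
Conditions: MeMgBr, Et2O, −78 to 0 °C; H2O/aq. NH4Cl
Reagents that add atoms: methylmagnesium bromide, C[Mg]Br
Why: Grignard addition installs the future C10 methyl; the new carbinol centre is irrelevant because it is oxidised next.

Step 13
Reactants: 17 (1RS)-1-[(4R)-2,2-dimethyl-1,3-dioxolan-4-yl]ethan-1-ol
Product: 18 1-[(4R)-2,2-dimethyl-1,3-dioxolan-4-yl]ethan-1-one
Conditions: Dess–Martin periodinane, pyridine, CH2Cl2, 0 °C to rt
Reagents that add atoms: none
Why: Dess–Martin oxidation gives the methyl ketone under buffered non-enolising conditions, so the α-alkoxy stereocentre is kept.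

Step 14
Reactants: 18 1-[(4R)-2,2-dimethyl-1,3-dioxolan-4-yl]ethan-1-one
Product: 19 (4S)-2,2-dimethyl-4-(prop-1-en-2-yl)-1,3-dioxolane
Conditions: Ph3PCH3Br, KN(SiMe3)2, THF, 0 °C; then 18, −78 to 0 °C
Reagents that add atoms: methyltriphenylphosphonium bromide, C[P+](c1ccccc1)(c1ccccc1)c1ccccc1.[Br-]
Why: Wittig methylenation with salt-free ylide at low temperature makes the C10 isopropenyl group faster than the ketone enolises (descriptor changes to S by priority only).

Step 15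
Reactants: 19 (4S)-2,2-dimethyl-4-(prop-1-en-2-yl)-1,3-dioxolane
Product: 20 (2S)-3-methylbut-3-ene-1,2-diol
Conditions: AcOH/H2O (4:1), 40 °C
Reagents that add atoms: none
Why: Mild acid hydrolysis of the acetonide frees the C8/C9 diol without allylic transposition.

Step 16
Reactants: 20 (2S)-3-methylbut-3-ene-1,2-diol
Product: 21 (2S)-3-methyl-1,2-bis[(triethylsilyl)oxy]but-3-ene
Conditions: Et3SiCl (2.4 equiv), imidazole, cat. DMAP, CH2Cl2, 0 °C to rt
Reagents that add atoms: triethylsilyl chloride, CC[Si](Cl)(CC)CC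
Why: Bis-silylation sets up the selective oxidative cleavage of the primary silyl ether in the next step.

Step 17
Reactants: 21 (2S)-3-methyl-1,2-bis[(triethylsilyl)oxy]but-3-ene
Product: 22 (2S)-3-methyl-2-[(triethylsilyl)oxy]but-3-enal
Conditions: (COCl)2, DMSO, CH2Cl2, −78 to −30 °C; then i-Pr2NEt, −78 to 0 °C; used crude
Reagents that add atoms: none
Why: Under Swern conditions the primary triethylsilyl ether is cleaved and oxidised directly to the aldehyde while the secondary one survives, and the hindered base at low temperature avoids enolisation of the α-silyloxy β,γ-unsaturated aldehyde.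

**Union and endgame**

Step 18
Reactants: 14 (5R)-3-(bromomethyl)-5-{(1E,3S)-3-[(tert-butyldimethylsilyl)oxy]-2-methylhexa-1,5-dien-1-yl}furan-2(5H)-one; 22 (2S)-3-methyl-2-[(triethylsilyl)oxy]but-3-enal
Product: 24 (4R,5R)-5-{(1E,3S)-3-[(tert-butyldimethylsilyl)oxy]-2-methylhexa-1,5-dien-1-yl}-4-{(1R,2S)-1-hydroxy-3-methyl-2-[(triethylsilyl)oxy]but-3-en-1-yl}-3-methylideneoxolan-2-one, via allylzinc bromide 23 (not isolated)
Conditions: Zn dust, THF/sat. aq. NH4Cl, 0 °C to rt; 22 (1.5 equiv)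
Reagents that add atoms: none
Why: Barbier allylation; the ring-locked allylzinc reacts at C7 through a Zimmerman–Traxler chair on the face anti to the C6 side chain (trans H6/H7, anti C7/C8), and this reagent-controlled sense matches Felkin–Anh addition to the α-silyloxy aldehyde, giving 7R and 8R anti to 9S.

Step 19
Reactants: 24 (4R,5R)-5-{(1E,3S)-3-[(tert-butyldimethylsilyl)oxy]-2-methylhexa-1,5-dien-1-yl}-4-{(1R,2S)-1-hydroxy-3-methyl-2-[(triethylsilyl)oxy]but-3-en-1-yl}-3-methylideneoxolan-2-one; 25 (2Z)-2-methylbut-2-enoic acid (angelic acid)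
Product: 27 (1R,2S)-1-[(2R,3S)-2-{(1E,3S)-3-[(tert-butyldimethylsilyl)oxy]-2-methylhexa-1,5-dien-1-yl}-4-methylidene-5-oxooxolan-3-yl]-3-methyl-2-[(triethylsilyl)oxy]but-3-en-1-yl (2Z)-2-methylbut-2-enoate, via mixed anhydride 26 (not isolated)
Conditions: 25, 2,4,6-Cl3C6H2COCl, Et3N, toluene, rt; then 24, toluene, 75 °C (no DMAP)
Reagents that add atoms: none
Why: Yamaguchi-type esterification through the trichlorobenzoyl mixed anhydride acylates the only free hydroxyl (O8) and, without nucleophilic catalyst, avoids angelate-to-tiglate isomerisation.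

Step 20
Reactants: 27 the O8 angelate, O9 triethylsilyl ether
Product: 28 (1R,2S)-1-[(2R,3S)-2-{(1E,3S)-3-[(tert-butyldimethylsilyl)oxy]-2-methylhexa-1,5-dien-1-yl}-4-methylidene-5-oxooxolan-3-yl]-2-hydroxy-3-methylbut-3-en-1-yl (2Z)-2-methylbut-2-enoate
Conditions: HF·pyridine, pyridine, THF, 0 °C
Reagents that add atoms: none
Why: Buffered fluoride desilylation removes the triethylsilyl ether selectively over the tert-butyldimethylsilyl ether, and the slightly acidic medium suppresses O8 to O9 acyl migration.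

Step 21
Reactants: 28 the O9 alcohol
Product: 29 (1R,2S)-2-(acetyloxy)-1-[(2R,3S)-2-{(1E,3S)-3-[(tert-butyldimethylsilyl)oxy]-2-methylhexa-1,5-dien-1-yl}-4-methylidene-5-oxooxolan-3-yl]-3-methylbut-3-en-1-yl (2Z)-2-methylbut-2-enoate
Conditions: Ac2O, pyridine, cat. DMAP, CH2Cl2, 0 °C to rt
Reagents that add atoms: acetic anhydride, CC(=O)OC(C)=O
Why: Standard acetylation of the free C9 allylic alcohol, done directly after desilylation so that the diester pattern (O8 angelate, O9 acetate) is fixed.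

Step 22
Reactants: 29 the acyclic diene lactone
Product: 30 (3aS,4R,5S,6Z,9S,10E,11aR)-5-(acetyloxy)-9-[(tert-butyldimethylsilyl)oxy]-6,10-dimethyl-3-methylidene-2-oxo-2,3,3a,4,5,8,9,11a-octahydrocyclodeca[b]furan-4-yl (2Z)-2-methylbut-2-enoate
Conditions: second-generation Hoveyda–Grubbs catalyst (H2IMes)Cl2Ru(=CH-C6H4-2-O-i-Pr) (15 mol%, in portions), toluene (1 mM), 90 °C, Ar sparge
Reagents that add atoms: none
Why: Ring-closing metathesis; the ruthenium carbene forms at the C1 vinyl and closes onto the 1,1-disubstituted C10 olefin, and the ten-membered ring that already holds the E C4=C5 alkene and the trans lactone should take the new trisubstituted alkene as Z, while the enoate alkenes are unreactive.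

Step 23
Reactants: 30 the O3 silyl ether of the target
Product: 31 (3aS,4R,5S,6Z,9S,10E,11aR)-5-(acetyloxy)-9-hydroxy-6,10-dimethyl-3-methylidene-2-oxo-2,3,3a,4,5,8,9,11a-octahydrocyclodeca[b]furan-4-yl (2Z)-2-methylbut-2-enoate
Conditions: HF·pyridine, THF, 0 °C to rt
Reagents that add atoms: none
Why: Fluoride desilylation under mildly acidic conditions frees the C3 hydroxyl without cleaving the acetate or angelate, adding to the α-methylene lactone or isomerising the angelate.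

## Compound list

1 | ethyl (2E)-3-methyl-4-oxobut-2-enoate | CCOC(=O)/C=C(\C)C=O | starting material
2 | ethyl (2E,4S)-4-hydroxy-3-methylhepta-2,6-dienoate | CCOC(=O)/C=C(\C)[C@@H](O)CC=C | intermediate
3 | ethyl (2E,4S)-4-[(tert-butyldimethylsilyl)oxy]-3-methylhepta-2,6-dienoate | CCOC(=O)/C=C(\C)[C@@H](O[Si](C)(C)C(C)(C)C)CC=C | intermediate
4 | (2E,4S)-4-[(tert-butyldimethylsilyl)oxy]-3-methylhepta-2,6-dien-1-ol | OC/C=C(\C)[C@@H](O[Si](C)(C)C(C)(C)C)CC=C | intermediate
5 | (2E,4S)-4-[(tert-butyldimethylsilyl)oxy]-3-methylhepta-2,6-dienal | O=C/C=C(\C)[C@@H](O[Si](C)(C)C(C)(C)C)CC=C | intermediate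
6 | prop-2-yn-1-ol | C#CCO | starting material
7 | triethyl(prop-2-yn-1-yloxy)silane | C#CCO[Si](CC)(CC)CC | intermediate
8 | methyl{3-[(triethylsilyl)oxy]prop-1-yn-1-yl}zinc (formed in the flask) | C[Zn]C#CCO[Si](CC)(CC)CC | intermediate
9 | (4R,5E,7S)-7-[(tert-butyldimethylsilyl)oxy]-6-methyl-1-[(triethylsilyl)oxy]deca-5,9-dien-2-yn-4-ol | O[C@@H](C#CCO[Si](CC)(CC)CC)/C=C(\C)[C@@H](O[Si](C)(C)C(C)(C)C)CC=C | intermediate
10 | sodium cyclic vinylalanate: 2,2-bis(2-methoxyethoxy)-1,2-oxaluminol-2-uide ring with Al on C11 and O6 (formed in the flask) | [Na+].COCCO[Al-]1(OCCOC)O[C@H](/C=C(\C)[C@@H](O[Si](C)(C)C(C)(C)C)CC=C)C=C1CO[Si](CC)(CC)CC | intermediate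
11 | (2Z,4R,5E,7S)-7-[(tert-butyldimethylsilyl)oxy]-2-iodo-6-methyl-1-[(triethylsilyl)oxy]deca-2,5,9-trien-4-ol | O[C@@H](/C=C(\I)CO[Si](CC)(CC)CC)/C=C(\C)[C@@H](O[Si](C)(C)C(C)(C)C)CC=C | intermediate
12 | (5R)-5-{(1E,3S)-3-[(tert-butyldimethylsilyl)oxy]-2-methylhexa-1,5-dien-1-yl}-3-{[(triethylsilyl)oxy]methyl}furan-2(5H)-one | CC[Si](CC)(CC)OCC1=C[C@@H](/C=C(\C)[C@@H](O[Si](C)(C)C(C)(C)C)CC=C)OC1=O | intermediate
13 | (5R)-5-{(1E,3S)-3-[(tert-butyldimethylsilyl)oxy]-2-methylhexa-1,5-dien-1-yl}-3-(hydroxymethyl)furan-2(5H)-one | OCC1=C[C@@H](/C=C(\C)[C@@H](O[Si](C)(C)C(C)(C)C)CC=C)OC1=O | intermediate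
14 | (5R)-3-(bromomethyl)-5-{(1E,3S)-3-[(tert-butyldimethylsilyl)oxy]-2-methylhexa-1,5-dien-1-yl}furan-2(5H)-one | BrCC1=C[C@@H](/C=C(\C)[C@@H](O[Si](C)(C)C(C)(C)C)CC=C)OC1=O | intermediate
15 | 1,2:5,6-di-O-isopropylidene-D-mannitol | CC1(C)OC[C@@H](O1)[C@@H](O)[C@H](O)[C@H]1COC(C)(C)O1 | starting material
16 | (4R)-2,2-dimethyl-1,3-dioxolane-4-carbaldehyde | O=C[C@H]1COC(C)(C)O1 | intermediate
17 | (1RS)-1-[(4R)-2,2-dimethyl-1,3-dioxolan-4-yl]ethan-1-ol (both carbinol epimers) | CC(O)[C@H]1COC(C)(C)O1 | intermediate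
18 | 1-[(4R)-2,2-dimethyl-1,3-dioxolan-4-yl]ethan-1-one | CC(=O)[C@H]1COC(C)(C)O1 | intermediate
19 | (4S)-2,2-dimethyl-4-(prop-1-en-2-yl)-1,3-dioxolane | CC(=C)[C@H]1COC(C)(C)O1 | intermediate
20 | (2S)-3-methylbut-3-ene-1,2-diol | CC(=C)[C@H](O)CO | intermediate
21 | (2S)-3-methyl-1,2-bis[(triethylsilyl)oxy]but-3-ene | CC(=C)[C@H](O[Si](CC)(CC)CC)CO[Si](CC)(CC)CC | intermediate
22 | (2S)-3-methyl-2-[(triethylsilyl)oxy]but-3-enal | CC(=C)[C@H](O[Si](CC)(CC)CC)C=O | intermediate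
23 | {[(5R)-5-{(1E,3S)-3-[(tert-butyldimethylsilyl)oxy]-2-methylhexa-1,5-dien-1-yl}-2-oxo-2,5-dihydrofuran-3-yl]methyl}zinc bromide (formed in the flask) | Br[Zn]CC1=C[C@@H](/C=C(\C)[C@@H](O[Si](C)(C)C(C)(C)C)CC=C)OC1=O | intermediate
24 | (4R,5R)-5-{(1E,3S)-3-[(tert-butyldimethylsilyl)oxy]-2-methylhexa-1,5-dien-1-yl}-4-{(1R,2S)-1-hydroxy-3-methyl-2-[(triethylsilyl)oxy]but-3-en-1-yl}-3-methylideneoxolan-2-one | C=C1C(=O)O[C@H](/C=C(\C)[C@@H](O[Si](C)(C)C(C)(C)C)CC=C)[C@H]1[C@@H](O)[C@@H](O[Si](CC)(CC)CC)C(C)=C | intermediate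
25 | (2Z)-2-methylbut-2-enoic acid (angelic acid) | C/C=C(/C)C(=O)O | starting material
26 | (2Z)-2-methylbut-2-enoic 2,4,6-trichlorobenzoic anhydride (formed in the flask) | C/C=C(/C)C(=O)OC(=O)c1c(Cl)cc(Cl)cc1Cl | intermediate
27 | (1R,2S)-1-[(2R,3S)-2-{(1E,3S)-3-[(tert-butyldimethylsilyl)oxy]-2-methylhexa-1,5-dien-1-yl}-4-methylidene-5-oxooxolan-3-yl]-3-methyl-2-[(triethylsilyl)oxy]but-3-en-1-yl (2Z)-2-methylbut-2-enoate | C=C1C(=O)O[C@H](/C=C(\C)[C@@H](O[Si](C)(C)C(C)(C)C)CC=C)[C@H]1[C@@H](OC(=O)/C(C)=C\C)[C@@H](O[Si](CC)(CC)CC)C(C)=C | intermediate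
28 | (1R,2S)-1-[(2R,3S)-2-{(1E,3S)-3-[(tert-butyldimethylsilyl)oxy]-2-methylhexa-1,5-dien-1-yl}-4-methylidene-5-oxooxolan-3-yl]-2-hydroxy-3-methylbut-3-en-1-yl (2Z)-2-methylbut-2-enoate | C=C1C(=O)O[C@H](/C=C(\C)[C@@H](O[Si](C)(C)C(C)(C)C)CC=C)[C@H]1[C@@H](OC(=O)/C(C)=C\C)[C@@H](O)C(C)=C | intermediate
29 | (1R,2S)-2-(acetyloxy)-1-[(2R,3S)-2-{(1E,3S)-3-[(tert-butyldimethylsilyl)oxy]-2-methylhexa-1,5-dien-1-yl}-4-methylidene-5-oxooxolan-3-yl]-3-methylbut-3-en-1-yl (2Z)-2-methylbut-2-enoate | C=C1C(=O)O[C@H](/C=C(\C)[C@@H](O[Si](C)(C)C(C)(C)C)CC=C)[C@H]1[C@@H](OC(=O)/C(C)=C\C)[C@@H](OC(C)=O)C(C)=C | intermediate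
30 | (3aS,4R,5S,6Z,9S,10E,11aR)-5-(acetyloxy)-9-[(tert-butyldimethylsilyl)oxy]-6,10-dimethyl-3-methylidene-2-oxo-2,3,3a,4,5,8,9,11a-octahydrocyclodeca[b]furan-4-yl (2Z)-2-methylbut-2-enoate | C=C1C(=O)O[C@@H]2/C=C(\C)[C@@H](O[Si](C)(C)C(C)(C)C)C/C=C(/C)[C@H](OC(C)=O)[C@H](OC(=O)/C(C)=C\C)[C@@H]12 | intermediate
31 | (3aS,4R,5S,6Z,9S,10E,11aR)-5-(acetyloxy)-9-hydroxy-6,10-dimethyl-3-methylidene-2-oxo-2,3,3a,4,5,8,9,11a-octahydrocyclodeca[b]furan-4-yl (2Z)-2-methylbut-2-enoate | C=C1C(=O)O[C@@H]2/C=C(\C)[C@@H](O)C/C=C(/C)[C@H](OC(C)=O)[C@H](OC(=O)/C(C)=C\C)[C@@H]12 | target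

## Step count

Total step count: 23.
Longest linear sequence: 15 steps (steps 1–4, 6–10, 18–23). The east branch (steps 11–17) and the alkyne branch (step 5) run in parallel, so 15/23 is below two thirds.

## Steps most likely to fail, with fallbacks

**Step 22 (ring-closing metathesis).** The carbene formed at the C1 vinyl may dimerise or stall instead of engaging the hindered, ester-flanked 1,1-disubstituted C10 olefin. The fallback is a relay ring closure that places the carbene on C10; it sets out from ketone 18 and comes back at 30. Ketone 18 is olefinated with the ylide from (hex-5-en-1-yl)triphenylphosphonium bromide (KN(SiMe3)2, THF, −78 to 0 °C) to give (4S)-2,2-dimethyl-4-(octa-2,7-dien-2-yl)-1,3-dioxolane F1, whose new alkene geometry is immaterial. The chemistry of steps 15–17 then gives (2S)-3-methylnona-3,8-diene-1,2-diol F2, (2S)-3-methyl-1,2-bis[(triethylsilyl)oxy]nona-3,8-diene F3 and (2S)-3-methyl-2-[(triethylsilyl)oxy]nona-3,8-dienal F4. Barbier union of F4 with bromide 14 as in step 18 gives the relay analogue of 24 F5. Esterification with 25, desilylation and acetylation as in steps 19–21 give the relay analogue of 27 F6, the relay analogue of 28 F7 and the relay analogue of 29 F8. On F8 the second-generation Hoveyda–Grubbs catalyst (H2IMes)Cl2Ru(=CH-C6H4-2-O-i-Pr) loads at the terminal vinyl of the relay arm and expels cyclopentene, which leaves the carbene on C10; closure onto the unhindered C1 vinyl then gives 30.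

**Step 18 (Barbier union).** The aqueous zinc conditions may erode the crude α-silyloxy aldehyde or give poor C7/C8 selectivity. The fallback replaces the in-flask allylzinc by an isolable allylboron reagent; it sets out from bromide 14 and comes back at 24. Bromide 14 is borylated with B2pin2 and Pd2(dba)3 (2.5 mol%) in THF at 50 °C through the π-allyl complex to give (5R)-5-{(1E,3S)-3-[(tert-butyldimethylsilyl)oxy]-2-methylhexa-1,5-dien-1-yl}-3-[(4,4,5,5-tetramethyl-1,3,2-dioxaborolan-2-yl)methyl]furan-2(5H)-one F9. F9 is then heated with aldehyde 22 in dry toluene (25–60 °C, or with 10 mol% Sc(OTf)3 at −78 °C); the closed chair allylboration gives the same trans, anti adduct, and aqueous work-up gives 24.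

**Step 6 (asymmetric alkynylation).** The β,β-disubstituted enal and the weakly acidic propargyl ether may give low conversion or low selectivity, and the facial sense must be verified. The fallback sets C6 by ketone reduction instead; it sets out from enal 5 and comes back at 9. The lithium acetylide of 7 (n-BuLi, THF, −78 °C) adds to 5 to give (4RS,5E,7S)-7-[(tert-butyldimethylsilyl)oxy]-6-methyl-1-[(triethylsilyl)oxy]deca-5,9-dien-2-yn-4-ol F10 as a C4 epimer mixture. MnO2 in CH2Cl2 oxidises it to (5E,7S)-7-[(tert-butyldimethylsilyl)oxy]-6-methyl-1-[(triethylsilyl)oxy]deca-5,9-dien-2-yn-4-one F11. Midland reduction with (R)-Alpine-Borane (B-isopinocampheyl-9-borabicyclo[3.3.1]nonane from (+)-α-pinene, neat, rt), in which the alkyne acts as the small group, gives the 4R alcohol 9.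

## Further compounds

F1 | step 22 | (4S)-2,2-dimethyl-4-(octa-2,7-dien-2-yl)-1,3-dioxolane (alkene isomer mixture) | CC(=CCCCC=C)[C@H]1COC(C)(C)O1
F2 | step 22 | (2S)-3-methylnona-3,8-diene-1,2-diol | CC(=CCCCC=C)[C@H](O)CO
F3 | step 22 | (2S)-3-methyl-1,2-bis[(triethylsilyl)oxy]nona-3,8-diene | CC(=CCCCC=C)[C@H](O[Si](CC)(CC)CC)CO[Si](CC)(CC)CC
F4 | step 22 | (2S)-3-methyl-2-[(triethylsilyl)oxy]nona-3,8-dienal | CC(=CCCCC=C)[C@H](O[Si](CC)(CC)CC)C=O
F5 | step 22 | relay analogue of 24: (4R,5R)-5-{(1E,3S)-3-[(tert-butyldimethylsilyl)oxy]-2-methylhexa-1,5-dien-1-yl}-4-{(1R,2S)-1-hydroxy-3-methyl-2-[(triethylsilyl)oxy]nona-3,8-dien-1-yl}-3-methylideneoxolan-2-one | C=C1C(=O)O[C@H](/C=C(\C)[C@@H](O[Si](C)(C)C(C)(C)C)CC=C)[C@H]1[C@@H](O)[C@@H](O[Si](CC)(CC)CC)C(C)=CCCCC=C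
F6 | step 22 | relay analogue of 27: O8 (2Z)-2-methylbut-2-enoate of F5 | C=C1C(=O)O[C@H](/C=C(\C)[C@@H](O[Si](C)(C)C(C)(C)C)CC=C)[C@H]1[C@@H](OC(=O)/C(C)=C\C)[C@@H](O[Si](CC)(CC)CC)C(C)=CCCCC=C
F7 | step 22 | relay analogue of 28: O9 alcohol from F6 | C=C1C(=O)O[C@H](/C=C(\C)[C@@H](O[Si](C)(C)C(C)(C)C)CC=C)[C@H]1[C@@H](OC(=O)/C(C)=C\C)[C@@H](O)C(C)=CCCCC=C
F8 | step 22 | relay analogue of 29: O9 acetate of F7 | C=C1C(=O)O[C@H](/C=C(\C)[C@@H](O[Si](C)(C)C(C)(C)C)CC=C)[C@H]1[C@@H](OC(=O)/C(C)=C\C)[C@@H](OC(C)=O)C(C)=CCCCC=C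
F9 | step 18 | (5R)-5-{(1E,3S)-3-[(tert-butyldimethylsilyl)oxy]-2-methylhexa-1,5-dien-1-yl}-3-[(4,4,5,5-tetramethyl-1,3,2-dioxaborolan-2-yl)methyl]furan-2(5H)-one | CC1(C)OB(CC2=C[C@@H](/C=C(\C)[C@@H](O[Si](C)(C)C(C)(C)C)CC=C)OC2=O)OC1(C)C
F10 | step 6 | (4RS,5E,7S)-7-[(tert-butyldimethylsilyl)oxy]-6-methyl-1-[(triethylsilyl)oxy]deca-5,9-dien-2-yn-4-ol (C4 epimers) | OC(C#CCO[Si](CC)(CC)CC)/C=C(\C)[C@@H](O[Si](C)(C)C(C)(C)C)CC=C
F11 | step 6 | (5E,7S)-7-[(tert-butyldimethylsilyl)oxy]-6-methyl-1-[(triethylsilyl)oxy]deca-5,9-dien-2-yn-4-one | O=C(C#CCO[Si](CC)(CC)CC)/C=C(\C)[C@@H](O[Si](C)(C)C(C)(C)C)CC=C
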